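**Retrosynthetic overview**
1. Feature used: ring B is a hexasubstituted benzene with an alternating ketide pattern. Its ether carbon (C–OAr) lies between the carbon bearing the depsidone ester oxygen and the carbon bearing the lactol CH. Both neighbours are former chain carbonyl carbons, so the crowded diaryl ether oxygen can be attached by SN2 to an sp3 carbon before ring B exists.
2. The lactol stereocentre comes from a benzyl carbonate made by dynamic kinetic resolution of the racemic lactol. The γ-lactol ring comes from a formyl acid, and the seven-membered ring from lactonisation of the ring A acid onto the ring B phenol.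
3. Ring B is opened at the bond between its carboxyl-bearing and formyl-bearing carbons, which leads back to an aryloxy diketo-dioxinone chain (aldol aromatisation).
4. The chain is assembled from a ring A aryloxyacetic Weinreb amide, the dienolate of 6-ethyl-dioxinone and dimethoxyacetic Weinreb amide. Ring A comes from 3,4,5-trimethoxytoluene.
5. Ring order: A (bought), B (step 11), seven-membered dioxepinone (step 15), γ-lactol (step 16). The stereocentre is set in step 17 and unveiled in step 18.

Key step: step 11

Assumption 1: the free lactol carbon equilibrates through the open formyl acid in base or protic media. It is therefore fixed on a configurationally stable carbonate and freed last in a neutral, cold, aprotic medium, and the product is kept as a solid.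
Assumption 2: the benzotetramisole for step 17 is defined as the enantiomer that gives the (S)-carbonate. The sense of induction must be confirmed on 28.

**Step 1**
Reactants: 1 3,4,5-trimethoxytoluene
Product: 2 2,3,4-trimethoxy-6-methylbenzaldehyde
Conditions: POCl3, DMF, 0 → 70 °C; then H2O
Reagents that add atoms: N,N-dimethylformamide, CN(C)C=O; water, O
Why: Vilsmeier–Haack formylation; the two free ring positions are equivalent and activated by ortho and para methoxy groups, so one aldehyde should result.

**Step 2**
Reactants: 2 2,3,4-trimethoxy-6-methylbenzaldehyde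
Product: 3 2,3-dihydroxy-4-methoxy-6-methylbenzaldehyde
Conditions: BCl3 (2.5 equiv), CH2Cl2, 0 °C → rt; then H2O
Reagents that add atoms: none
Why: Chelation-directed Lewis-acid ether cleavage; boron held by the formyl oxygen removes the ortho methyl, then closes a five-membered cyclic borate by removing the adjacent one, and this borate is too weakly acidic to attack the 4-methoxy group.

**Step 3**
Reactants: 3 2,3-dihydroxy-4-methoxy-6-methylbenzaldehyde
Product: 4 3-(benzyloxy)-2-hydroxy-4-methoxy-6-methylbenzaldehyde
Conditions: NaH (2.1 equiv), DMF, 0 °C; BnBr (1.0 equiv), 0 °C → rt; then 1 M HCl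
Reagents that add atoms: benzyl bromide, BrCc1ccccc1
Why: Williamson etherification of the catecholate dianion; the oxide ortho to the formyl group is delocalised into the carbonyl and chelated to sodium, so one equivalent of halide should go to the more basic 3-oxide.

**Step 4**
Reactants: 4 3-(benzyloxy)-2-hydroxy-4-methoxy-6-methylbenzaldehyde; 5 2-chloro-N-methoxy-N-methylacetamide
Product: 6 2-[2-(benzyloxy)-6-formyl-3-methoxy-5-methylphenoxy]-N-methoxy-N-methylacetamide
Conditions: K2CO3, NaI (cat.), DMF, 50 °C
Reagents that add atoms: none
Why: Finkelstein-assisted Williamson etherification (SN2) that creates the future diaryl ether C–O bond; the amide α-protons are too weakly acidic for K2CO3 to start the aldol closure onto the aldehyde that α-halo ketones undergo.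

**Step 5**
Reactants: 6 2-[2-(benzyloxy)-6-formyl-3-methoxy-5-methylphenoxy]-N-methoxy-N-methylacetamide
Product: 7 3-(benzyloxy)-4-methoxy-2-{2-[methoxy(methyl)amino]-2-oxoethoxy}-6-methylbenzoic acid
Conditions: NaClO2, NaH2PO4, 2-methyl-2-butene, tBuOH–H2O, rt
Reagents that add atoms: sodium chlorite, [Na+].[O-]Cl=O
Why: Pinnick oxidation; it tolerates hindered aldehydes, benzyl ethers and amides, and the alkene removes hypochlorous acid before it can chlorinate the electron-rich ring A.

**Step 6**
Reactants: 7 3-(benzyloxy)-4-methoxy-2-{2-[methoxy(methyl)amino]-2-oxoethoxy}-6-methylbenzoic acid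
Product: 8 tert-butyl 3-(benzyloxy)-4-methoxy-2-{2-[methoxy(methyl)amino]-2-oxoethoxy}-6-methylbenzoate
Conditions: Cl3CC(=NH)OtBu, CH2Cl2–cyclohexane, rt
Reagents that add atoms: tert-butyl 2,2,2-trichloroacetimidate, CC(C)(C)OC(=N)C(Cl)(Cl)Cl
Why: Imidate esterification (SN1-type O-alkylation of the acid); the bond forms at the carboxyl oxygen and not at the acyl carbon, so the two ortho substituents do not hinder it.

**Step 7**
Reactants: 9 2,2,6-trimethyl-4H-1,3-dioxin-4-one
Product: 11 6-ethyl-2,2-dimethyl-4H-1,3-dioxin-4-one, via lithium dienolate 10 (not isolated)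
Conditions: LiN(iPr)2, THF–DMPU, −78 °C; MeI, −78 → −20 °C
Reagents that add atoms: iodomethane, CI
Why: γ-Alkylation of the extended dioxinone dienolate, a known regiochemical preference in dipolar cosolvent; placing the ring B methyl here avoids a later mono-methylation of an active methylene.

**Step 8**
Reactants: 8 tert-butyl 3-(benzyloxy)-4-methoxy-2-{2-[methoxy(methyl)amino]-2-oxoethoxy}-6-methylbenzoate; 11 6-ethyl-2,2-dimethyl-4H-1,3-dioxin-4-one
Product: 13 tert-butyl 3-(benzyloxy)-2-[3-(2,2-dimethyl-4-oxo-4H-1,3-dioxin-6-yl)-2-oxobutoxy]-4-methoxy-6-methylbenzoate (racemic at a labile methine), via lithium dienolate 12 (not isolated)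
Conditions: 11 (1.5 equiv), LiN(iPr)2 (1.4 equiv), THF, −78 °C; then 8, −78 → −30 °C; AcOH, −78 °C
Reagents that add atoms: none
Why: Weinreb ketone synthesis with a vinylogous (γ-selective) dienolate; the chelated tetrahedral adduct lasts until the quench, which prevents over-addition and proton exchange, and the slight deficit of amide base leaves the ring A methyl ortho to the ester unmetalated.

**Step 9**
Reactants: 14 methyl dimethoxyacetate
Product: 15 N,2,2-trimethoxy-N-methylacetamide
Conditions: MeNHOMe·HCl, iPrMgCl, THF, −20 → 0 °C; then aq. NH4Cl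
Reagents that add atoms: N,O-dimethylhydroxylamine hydrochloride, CNOC.Cl
Why: Weinreb amide formation by magnesium amide aminolysis of an activated ester that is hardly enolisable; the acetal is inert to base.

**Step 10**
Reactants: 13 keto-dioxinone; 15 N,2,2-trimethoxy-N-methylacetamide
Product: 17 tert-butyl 3-(benzyloxy)-2-{[5-(2,2-dimethyl-4-oxo-4H-1,3-dioxin-6-yl)-1,1-dimethoxy-2,4-dioxohexan-3-yl]oxy}-4-methoxy-6-methylbenzoate (diastereomer/enol mixture), via dilithium dianion 16 (not isolated)
Conditions: LiN(iPr)2 (2.1 equiv), THF, −78 → −40 °C; 15, −78 → −40 °C; AcOH, −78 °C; used after a short filtration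
Reagents that add atoms: none
Why: Claisen-type acylation of a β-dicarbonyl dianion with a Weinreb amide, the standard entry to diketo-dioxinones; the second deprotonation takes the aryloxy-activated CH2, which is more acidic than the ring A methyl, and at low temperature the doubly ortho-flanked tert-butyl ester resists five-ring closure to a benzofuranone.

**Step 11**
Reactants: 17 aryloxy diketo-dioxinone
Product: 19 tert-butyl 3-(benzyloxy)-2-{[5-(dimethoxymethyl)-7-hydroxy-2,2,8-trimethyl-4-oxo-4H-1,3-benzodioxin-6-yl]oxy}-4-methoxy-6-methylbenzoate, via aldol carbinol 18 (not isolated)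
Conditions: Et3N (5 equiv), CH2Cl2, rt
Reagents that add atoms: none
Why: Et3N removes the proton of the methyl-bearing carbon between the dioxinone and the first ketone, and the extended dienolate attacks the acetal-bearing ketone six atoms away through the dioxinone α-carbon (C5) to give carbinol 18, which loses water and enolises its remaining ketone, so the new bond joins the carboxyl-bearing and dimethoxymethyl-bearing carbons of ring B. The closest known reaction type is the amine-induced aldol aromatisation of diketo-dioxinones to isopropylidene-protected resorcylates, applied here to a chain that also carries methyl, aryloxy and acetal groups. Ring B closes in a 6-(enolexo)-exo-trig mode, and no stereocentre results because all sp3 centres of 17 and 18 in the new ring are erased on aromatisation. The step needs C–C aldol closure in preference to O-cyclisation or Claisen closure: the acetonide ties up the enol oxygen and carboxyl that a pyrone would need, room temperature keeps the dioxinone from fragmenting to an acylketene, and the ring double bond holds the ester carbonyl trans to the chain, out of reach of the central carbanion. The acetal ketone is the most electrophilic carbonyl of the chain, the aryloxy carbon has only carbonyl or fully substituted neighbours so aryloxide has no E1cB exit, and the hindered tert-butyl ester of ring A is not attacked by the stabilised central enolate.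

**Step 12**
Reactants: 19 ring B resorcylate acetonide
Product: 20 tert-butyl 3-(benzyloxy)-2-{[5-(dimethoxymethyl)-7-(methoxymethoxy)-2,2,8-trimethyl-4-oxo-4H-1,3-benzodioxin-6-yl]oxy}-4-methoxy-6-methylbenzoate
Conditions: NaH, MOMCl, THF–DMF, 0 °C
Reagents that add atoms: chloromethyl methyl ether, COCCl
Why: Williamson-type acetal protection of the only free phenol; left free, it would become a phenoxide para to the dioxinone carbonyl and deactivate that carbonyl towards alkoxide in step 13, and the group is removed at no extra cost in step 14.

**Step 13**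
Reactants: 20 MOM-protected resorcylate acetonide
Product: 22 tert-butyl 3-(benzyloxy)-2-[4-(benzyloxy)-6-(dimethoxymethyl)-2-(methoxymethoxy)-3-methyl-5-(prop-2-enyloxycarbonyl)phenoxy]-4-methoxy-6-methylbenzoate, via sodium phenoxide 21 (not isolated)
Conditions: allyl alcohol (3 equiv), NaH (1.5 equiv), THF, 0 °C → rt; then BnBr, Bu4NI, DMF, rt
Reagents that add atoms: allyl alcohol, C=CCO; benzyl bromide, BrCc1ccccc1
Why: Alkoxide transesterification of the benzodioxinone with loss of acetone, followed by Williamson benzylation of the released phenoxide; the planar cyclic acyl group is open to attack despite its ortho substituent, while the tert-butyl ester, acetal and MOM ether are inert to alkoxide.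

**Step 14**
Reactants: 22 fully protected diaryl ether
Product: 23 3-(benzyloxy)-2-[4-(benzyloxy)-6-formyl-2-hydroxy-3-methyl-5-(prop-2-enyloxycarbonyl)phenoxy]-4-methoxy-6-methylbenzoic acid
Conditions: TFA–CH2Cl2–H2O, 0 °C → rt
Reagents that add atoms: water, O
Why: Acidolysis; the tert-butyl ester cleaves by alkyl–oxygen fission regardless of hindrance, the MOM ether and dimethyl acetal hydrolyse in the same medium, and the allyl ester and benzyl ethers should survive a short exposure.

**Step 15**
Reactants: 23 seco acid
Product: 25 depsidone (11H-dibenzo[b,e][1,4]dioxepin-11-one) with OBn, OMe and CH3 on ring A and CH3, OBn, CO2-allyl and CHO on ring B, via mixed trifluoroacetic anhydride 24 (not isolated)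
Conditions: (CF3CO)2O, toluene, high dilution, 0 °C → rt
Reagents that add atoms: none
Why: Mixed-anhydride lactonisation, the classical depside and depsidone ester closure; the electron-rich 2,6-disubstituted acid is readily activated, and the single free phenol sits ortho to the ether in position for a 7-exo-trig closure.

**Step 16**
Reactants: 25 depsidone allyl ester aldehyde
Product: 27 racemic lactol 4,11-bis(benzyloxy)-1-hydroxy-10-methoxy-5,8-dimethyl-1H-isobenzofuro[4,5-b][1,4]benzodioxepine-3,7-dione, via open formyl acid 26 (not isolated)
Conditions: Pd(PPh3)4 (5 mol %), p-TolSO2H, CH2Cl2, rt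
Reagents that add atoms: none
Why: Tsuji–Trost deallylation by zerovalent palladium with a non-basic sulfinic acid trap that spares the aryl ester and the aldehyde; the freed 2-formylbenzoic acid closes by ring–chain tautomerism (5-exo-trig) to the hydroxyphthalide, necessarily racemic.

**Step 17**
Reactants: 27 racemic lactol
Product: 28 (S)-benzyl carbonate of lactol 27 (same spatial arrangement as the target; the descriptor is S because the carbonate oxygen outranks the lactone oxygen)
Conditions: benzotetramisole (10 mol %, enantiomer giving (S)-28), (BnOCO)2O (2 equiv), iPr2NEt (0.2 equiv), Na2SO4, CHCl3, −20 °C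
Reagents that add atoms: dibenzyl dicarbonate, O=C(OCc1ccccc1)OC(=O)OCc1ccccc1
Why: Proposed new method: the lactol enantiomers interconvert through the open formyl carboxylate under the amine, while the N-benzyloxycarbonyl isothiouronium ion formed from catalyst and dicarbonate should transfer its group faster to one of them (ring B stacked on the cationic catalyst, as in the benzylic carbinol model), which sets the lactol carbon; the closest known reaction types are the acylative dynamic kinetic resolution of lactols and 3-hydroxyphthalides with anhydrides under chiral Lewis-base catalysis and the isothiourea-catalysed carboxyl transfer of enol carbonates, and a carbonate is chosen because it alone can later be removed without base, acid or water.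

**Step 18**
Reactants: 28 (S)-benzyl carbonate
Product: 31 target (1R)-1,4,11-trihydroxy-10-methoxy-5,8-dimethyl-1H-isobenzofuro[4,5-b][1,4]benzodioxepine-3,7-dione, via lactol hydrogen carbonate 29 (not isolated), via (R)-lactol dibenzyl ether 30 (not isolated)
Conditions: H2 (1 atm), Pd/C, EtOAc, 0 °C; cold filtration, evaporation below 5 °C, precipitation from cold EtOAc–hexane
Reagents that add atoms: none
Why: Hydrogenolysis of the benzyl carbonate and the benzyl aryl ethers; only O–CH2Ph bonds break, and the hydrogen carbonate loses CO2 without touching the C–O bond at the stereocentre, so configuration is retained (S becomes R through priority rules alone), while the neutral, aprotic, cold medium offers no catalyst for ring–chain tautomerism.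

**Compound list**
1 | 3,4,5-trimethoxytoluene | COc1cc(C)cc(OC)c1OC | starting material
2 | 2,3,4-trimethoxy-6-methylbenzaldehyde | COc1cc(C)c(C=O)c(OC)c1OC | intermediate
3 | 2,3-dihydroxy-4-methoxy-6-methylbenzaldehyde | COc1cc(C)c(C=O)c(O)c1O | intermediate
4 | 3-(benzyloxy)-2-hydroxy-4-methoxy-6-methylbenzaldehyde | COc1cc(C)c(C=O)c(O)c1OCc1ccccc1 | intermediate
5 | 2-chloro-N-methoxy-N-methylacetamide | CON(C)C(=O)CCl | starting material
6 | 2-[2-(benzyloxy)-6-formyl-3-methoxy-5-methylphenoxy]-N-methoxy-N-methylacetamide | COc1cc(C)c(C=O)c(OCC(=O)N(C)OC)c1OCc1ccccc1 | intermediate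
7 | 3-(benzyloxy)-4-methoxy-2-{2-[methoxy(methyl)amino]-2-oxoethoxy}-6-methylbenzoic acid | COc1cc(C)c(C(=O)O)c(OCC(=O)N(C)OC)c1OCc1ccccc1 | intermediate
8 | tert-butyl ester of 7 (ring A fragment) | COc1cc(C)c(C(=O)OC(C)(C)C)c(OCC(=O)N(C)OC)c1OCc1ccccc1 | intermediate
9 | 2,2,6-trimethyl-4H-1,3-dioxin-4-one | CC1=CC(=O)OC(C)(C)O1 | starting material
10 | lithium dienolate of 9 | C=C1C=C([O-])OC(C)(C)O1.[Li+] | intermediate
11 | 6-ethyl-2,2-dimethyl-4H-1,3-dioxin-4-one | CCC1=CC(=O)OC(C)(C)O1 | intermediate
12 | lithium dienolate of 11 | CC=C1C=C([O-])OC(C)(C)O1.[Li+] | intermediate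
13 | aryloxy keto-dioxinone (racemic, labile methine) | COc1cc(C)c(C(=O)OC(C)(C)C)c(OCC(=O)C(C)C2=CC(=O)OC(C)(C)O2)c1OCc1ccccc1 | intermediate
14 | methyl dimethoxyacetate | COC(OC)C(=O)OC | starting material
15 | N,2,2-trimethoxy-N-methylacetamide | COC(OC)C(=O)N(C)OC | intermediate
16 | dilithium dianion of 13 | COc1cc(C)c(C(=O)OC(C)(C)C)c(OC=C([O-])C(C)=C2C=C([O-])OC(C)(C)O2)c1OCc1ccccc1.[Li+].[Li+] | intermediate
17 | aryloxy diketo-dioxinone, key-step precursor (diastereomer/enol mixture) | COc1cc(C)c(C(=O)OC(C)(C)C)c(OC(C(=O)C(C)C2=CC(=O)OC(C)(C)O2)C(=O)C(OC)OC)c1OCc1ccccc1 | intermediate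
18 | aldol carbinol (diastereomer mixture) | COc1cc(C)c(C(=O)OC(C)(C)C)c(OC2C(=O)C(C)=C3OC(C)(C)OC(=O)C3C2(O)C(OC)OC)c1OCc1ccccc1 | intermediate
19 | ring B resorcylate acetonide, key-step product | COc1cc(C)c(C(=O)OC(C)(C)C)c(Oc2c(O)c(C)c3OC(C)(C)OC(=O)c3c2C(OC)OC)c1OCc1ccccc1 | intermediate
20 | MOM ether of 19 | COc1cc(C)c(C(=O)OC(C)(C)C)c(Oc2c(OCOC)c(C)c3OC(C)(C)OC(=O)c3c2C(OC)OC)c1OCc1ccccc1 | intermediate
21 | sodium phenoxide of the allyl ester | COc1cc(C)c(C(=O)OC(C)(C)C)c(Oc2c(OCOC)c(C)c([O-])c(C(=O)OCC=C)c2C(OC)OC)c1OCc1ccccc1.[Na+] | intermediate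
22 | allyl ester, ring B benzyl ether | COc1cc(C)c(C(=O)OC(C)(C)C)c(Oc2c(OCOC)c(C)c(OCc3ccccc3)c(C(=O)OCC=C)c2C(OC)OC)c1OCc1ccccc1 | intermediate
23 | seco acid with free phenol and aldehyde | COc1cc(C)c(C(=O)O)c(Oc2c(O)c(C)c(OCc3ccccc3)c(C(=O)OCC=C)c2C=O)c1OCc1ccccc1 | intermediate
24 | mixed trifluoroacetic anhydride of 23 | COc1cc(C)c(C(=O)OC(=O)C(F)(F)F)c(Oc2c(O)c(C)c(OCc3ccccc3)c(C(=O)OCC=C)c2C=O)c1OCc1ccccc1 | intermediate
25 | depsidone allyl ester aldehyde | COc1cc(C)c2c(c1OCc1ccccc1)Oc1c(c(C)c(OCc3ccccc3)c(C(=O)OCC=C)c1C=O)OC2=O | intermediate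
26 | open formyl acid | COc1cc(C)c2c(c1OCc1ccccc1)Oc1c(c(C)c(OCc3ccccc3)c(C(=O)O)c1C=O)OC2=O | intermediate
27 | racemic lactol, bis(benzyl ether) | COc1cc(C)c2c(c1OCc1ccccc1)Oc1c(c(C)c(OCc4ccccc4)c3c1C(O)OC3=O)OC2=O | intermediate
28 | (S)-lactol benzyl carbonate | COc1cc(C)c2c(c1OCc1ccccc1)Oc1c(c(C)c(OCc4ccccc4)c3c1[C@H](OC(=O)OCc1ccccc1)OC3=O)OC2=O | intermediate
29 | (S)-lactol hydrogen carbonate | COc1cc(C)c2c(c1OCc1ccccc1)Oc1c(c(C)c(OCc4ccccc4)c3c1[C@H](OC(=O)O)OC3=O)OC2=O | intermediate
30 | (R)-lactol, bis(benzyl ether) | COc1cc(C)c2c(c1OCc1ccccc1)Oc1c(c(C)c(OCc4ccccc4)c3c1[C@H](O)OC3=O)OC2=O | intermediate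
31 | CNP0211607.1, (R)-lactol depsidone | COc1cc(C)c2c(c1O)Oc1c(c(C)c(O)c3c1[C@H](O)OC3=O)OC2=O | target

**Total step count:** 18. **Longest linear sequence:** 16 (steps 1–6, 8, 10–18).

**Steps most likely to fail**

Step 17. Three things could lower the enantiomeric purity. The catalyst may discriminate poorly at a carbinol wedged against the diaryl ether. The amine alone may transfer the carbonate without the catalyst. The open formyl carboxylate may be captured as its benzyl ester. The fallback uses known chemistry and sets out from 27. Benzyl chloroformate and pyridine in CH2Cl2 at 0 °C give the racemic lactol benzyl carbonate F1, which is configurationally stable. Preparative chromatography on a chiral stationary phase (supercritical CO2–iPrOH, immobilised amylose carbamate) separates 28 from the (R)-antipode of 28 F2, which is set aside. The route is rejoined at 28.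

Step 11. The chain may rest as the stabilised enolate of its central aryloxy diketone without folding. It may also lose the dimethoxyacetyl unit by retro-Claisen cleavage, or stop at the carbinol without dehydrating. The fallback sets out from 17 and forms the same bond from an open chain. Heating in toluene at 110 °C with allyl alcohol expels acetone by cycloreversion, and the acylketene is trapped as the allyl 6-aryloxy-8,8-dimethoxy-4-methyl-3,5,7-trioxooctanoate F3. Its free β-keto ester methylene is a less hindered and more acidic nucleophile than the dioxinone carbon. Cs2CO3 in THF followed by AcOH effects the aldol aromatisation to the allyl resorcylate with two free phenols F4. MOMCl and iPr2NEt protect only the phenol that is not hydrogen-bonded to the ester, giving the mono-MOM allyl resorcylate F5. BnBr, K2CO3 and DMF then give 22, where the route is rejoined.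

Step 18. The benzylic C–O bond at the lactol carbon may be hydrogenolysed. Configuration may also erode by ring–chain tautomerism while the hindered aryl benzyl ethers cleave slowly. The fallback sets out from 27 and replaces the final heterogeneous hydrogenolysis by homogeneous π-allyl chemistry. H2 and Pd/C in EtOAc, applied while no configuration is at stake, give the racemic target F6. The appropriate enantiomer of benzotetramisole with excess diallyl dicarbonate gives the (S)-tris(allyl carbonate) F7; allyl chloroformate followed by chiral-phase separation is the alternative. The phenols are carbonated without stereochemical consequence. Pd(PPh3)4 and p-TolSO2H in CH2Cl2 at −20 °C remove all three groups in a weakly acidic, hydride-free medium and deliver 31.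

**Further compounds**
F1 | step 17 | racemic lactol benzyl carbonate | COc1cc(C)c2c(c1OCc1ccccc1)Oc1c(c(C)c(OCc4ccccc4)c3c1C(OC(=O)OCc1ccccc1)OC3=O)OC2=O
F2 | step 17 | (R)-antipode of 28 | COc1cc(C)c2c(c1OCc1ccccc1)Oc1c(c(C)c(OCc4ccccc4)c3c1[C@@H](OC(=O)OCc1ccccc1)OC3=O)OC2=O
F3 | step 11 | allyl 6-aryloxy-8,8-dimethoxy-4-methyl-3,5,7-trioxooctanoate | COc1cc(C)c(C(=O)OC(C)(C)C)c(OC(C(=O)C(C)C(=O)CC(=O)OCC=C)C(=O)C(OC)OC)c1OCc1ccccc1
F4 | step 11 | allyl resorcylate with two free phenols | COc1cc(C)c(C(=O)OC(C)(C)C)c(Oc2c(O)c(C)c(O)c(C(=O)OCC=C)c2C(OC)OC)c1OCc1ccccc1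
F5 | step 11 | mono-MOM allyl resorcylate | COc1cc(C)c(C(=O)OC(C)(C)C)c(Oc2c(OCOC)c(C)c(O)c(C(=O)OCC=C)c2C(OC)OC)c1OCc1ccccc1
F6 | step 18 | racemic target | COc1cc(C)c2c(c1O)Oc1c(c(C)c(O)c3c1C(O)OC3=O)OC2=O
F7 | step 18 | (S)-tris(allyl carbonate) | COc1cc(C)c2c(c1OC(=O)OCC=C)Oc1c(c(C)c(OC(=O)OCC=C)c3c1[C@H](OC(=O)OCC=C)OC3=O)OC2=O
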